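**Retrosynthetic overview** (ring numbered O1–O2–C3(OMe)–C4–C5–C6 throughout)
1. The strategy rests on the ring bond C4–C5 of the 1,2-dioxane: it is the only ring C–C bond lying between both peroxy-substituted carbons, the ketal carbon C3 and the carbinol carbon C6. Opened as C4=C5, it leaves an open-chain peroxide with one vinyl group on C3 and one on C6; the single ring is closed by olefin metathesis with the O–O bond already present (step 10).
2. That peroxide is a mixed peroxyketal made from the (R)-allylic hydroperoxide 8 and the vinyl ketal 14. C6 comes from a lipase-resolved 3-hydroxypent-4-enoate via (S)-2-vinyloxetane, which H2O2 opens with inversion.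
3. C3 is left uncontrolled until after ring closure and diimide saturation; acidic methanol then equilibrates it to the axial-methoxy epimer and frees the C6 hydroxyethyl arm.
4. Side chains come last: the chloropropyl group on C3 (inert to the ruthenium carbene, unlike an enyne) becomes the iodide and is coupled at its sp3 carbon with (E)-tridec-3-en-1-yne, made from undec-1-yne. The C6 arm is then oxidised to the acetic acid.

Key step: step 10

Assumption: the lipase is taken to acylate the (S)-enantiomer of 1 (size model with CH2CO2Et as the large and vinyl as the medium group); if the preference were the opposite, the unreacted alcohol would be carried into step 2 in place of the acetate.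

**Route**

Step 1
Reactants: 1 rac-ethyl 3-hydroxypent-4-enoate
Product: 2 ethyl (S)-3-acetoxypent-4-enoate
Conditions: Amano lipase PS, vinyl acetate (3 equiv), pentane, 4 Å MS, 30 °C, to ca. 50% conversion; chromatography
Reagents that add atoms: vinyl acetate, CC(=O)OC=C
Why: Enzymatic kinetic resolution by irreversible transesterification, in which the (S)-alcohol should be acylated much faster, so the acetate carries the centre that becomes C6 after one later inversion.

Step 2
Reactants: 2 ethyl (S)-3-acetoxypent-4-enoate
Product: 3 (S)-pent-4-ene-1,3-diol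
Conditions: LiAlH4 (1.5 equiv), Et2O, 0 °C; Fieser work-up
Reagents that add atoms: none
Why: Hydride reduction of the ethyl ester to the primary alcohol with reductive removal of the acetate; the C–O bond at the stereocentre is not broken, so (S) is kept.

Step 3
Reactants: 3 (S)-pent-4-ene-1,3-diol
Product: 5 (S)-2-vinyloxetane, via primary monotosylate 4 (not isolated)
Conditions: n-BuLi (1.0 equiv), THF, 0 °C; TsCl (1.0 equiv), 0 °C; n-BuLi (1.0 equiv), 0 → 40 °C; fractional distillation (volatile)
Reagents that add atoms: none
Why: One-pot sulfonylation of the less hindered primary alkoxide followed by intramolecular Williamson etherification (4-exo-tet) from the secondary alkoxide; the stereocentre keeps its C–O bond and its configuration.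

Step 4
Reactants: 5 (S)-2-vinyloxetane
Product: 6 (R)-3-hydroperoxypent-4-en-1-ol
Conditions: anhydrous H2O2 in Et2O (5 equiv), Me3SiOTf (0.1 equiv), Et2O, −78 → −20 °C; solid NaHCO3
Reagents that add atoms: hydrogen peroxide, OO
Why: Lewis-acid-catalysed, strain-driven ring opening of the oxetane by H2O2 at the allylic C2–O bond in an SN2-type displacement, so the hydroperoxy group enters with inversion, (S) to (R), and fixes the configuration of the future C6.

Step 5
Reactants: 6 (R)-3-hydroperoxypent-4-en-1-ol
Product: 8 (R)-tert-butyl[(3-hydroperoxypent-4-en-1-yl)oxy]dimethylsilane, via bis-silyl derivative 7 (not isolated)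
Conditions: TBSCl (2.3 equiv), imidazole (5 equiv), DMF, 0 °C; then K2CO3 (0.3 equiv), MeOH, 0 °C
Reagents that add atoms: tert-butyldimethylsilyl chloride, CC(C)(C)[Si](C)(C)Cl
Why: Exhaustive silylation followed by chemoselective methanolysis of the O–O–Si bond, the peroxide anion being a far better leaving group than an alkoxide, should leave the primary silyl ether and the free hydroperoxide; the stereocentre is not involved.

Step 6
Reactants: 9 4-chlorobutanoyl chloride
Product: 11 6-chlorohex-1-en-3-one, via 1,6-dichlorohexan-3-one 10 (not isolated)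
Conditions: ethylene (1 atm), AlCl3 (1.1 equiv), CH2Cl2, 0 → 20 °C; ice/HCl work-up; then Et3N (1.2 equiv), Et2O, 0 °C
Reagents that add atoms: ethylene, C=C
Why: Friedel–Crafts-type acylation of ethylene gives the β-chloroethyl ketone, which loses HCl by E1cB elimination with the amine; the γ-chloride has no such activation and stays.

Step 7
Reactants: 11 6-chlorohex-1-en-3-one
Product: 13 1-bromo-6-chloro-3,3-dimethoxyhexane, via 1-bromo-6-chlorohexan-3-one 12 (not isolated)
Conditions: HBr (gas, 1.1 equiv), CH2Cl2, −10 °C; then HC(OMe)3 (3 equiv), MeOH, 0 → 20 °C; NaHCO3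
Reagents that add atoms: hydrogen bromide, Br; trimethyl orthoformate, COC(OC)OC
Why: Conjugate hydrobromination of the vinyl ketone followed by acid-catalysed ketalisation with the orthoformate as dehydrating agent, the usual way to mask a vinyl ketone as a β-bromo ketal.

Step 8
Reactants: 13 1-bromo-6-chloro-3,3-dimethoxyhexane
Product: 14 6-chloro-3,3-dimethoxyhex-1-ene
Conditions: KOtBu (1.05 equiv), THF, 0 °C
Reagents that add atoms: none
Why: E2 dehydrobromination with a hindered alkoxide; bromide leaves far faster than the primary chloride and the bulky base disfavours substitution, so only the vinyl ketal should form.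

Step 9
Reactants: 8 (R)-tert-butyl[(3-hydroperoxypent-4-en-1-yl)oxy]dimethylsilane; 14 6-chloro-3,3-dimethoxyhex-1-ene (2 equiv)
Product: 15 tert-butyl{[(3R)-3-[(6-chloro-3-methoxyhex-1-en-3-yl)peroxy]pent-4-en-1-yl]oxy}dimethylsilane (both epimers at the ketal carbon)
Conditions: pyridinium p-toluenesulfonate (5 mol%), CH2Cl2, 5 Å MS, 0 °C; K2CO3 quench
Reagents that add atoms: none
Why: Acid-catalysed transketalisation (peroxyketal exchange): loss of methanol gives the oxocarbenium ion, which the hydroperoxide should capture at the ketal carbon under kinetic conditions (low temperature, weak acid, excess ketal) rather than at the vinyl terminus; the O–C6 bond is untouched, so C6 keeps its configuration, and the ketal carbon forms as both epimers, which does not matter here.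

Step 10
Reactants: 15 mixed bis-allylic peroxyketal (both C3 epimers)
Product: 16 (6R)-3-(3-chloropropyl)-3-methoxy-6-[2-(tert-butyldimethylsilyloxy)ethyl]-3,6-dihydro-1,2-dioxine (both C3 epimers)
Conditions: second-generation Hoveyda–Grubbs catalyst, RuCl2(H2IMes)(=CH-C6H4-2-OiPr) (5 mol%), CH2Cl2 (5 mM), 40 °C, argon sparge; ethyl vinyl ether quench, rapid filtration through silica
Reagents that add atoms: none
Why: The ruthenium alkylidene should engage the less hindered vinyl group on C6 by [2+2] cycloaddition and cycloreversion of a ruthenacyclobutane, and the new alkylidene then adds intramolecularly to the vinyl group on C3; collapse of the second ruthenacyclobutane forms C4=C5 and releases ethylene. This is ring-closing olefin metathesis of a diene whose tether contains a dialkyl peroxide, a reaction type already demonstrated for allylic peroxides. The one ring, the 1,2-dioxine, closes by forming the C4=C5 bond between two monosubstituted terminal alkenes, and the six-membered ring enforces the Z double bond. No stereocentre is created: C6 carries the configuration set in step 4 and is not touched, and both C3 epimers should cyclise because the skewed C–O–O–C arrangement holds the two vinyl groups near each other in either. The step needs chemoselectivity for the alkenes over the O–O bond and ring closure over oligomerisation. A phosphine-free catalyst (no free phosphine to reduce the peroxide), the absence of O–H and alkyne groups (silyl ether, chloropropyl stub) and high dilution should secure both.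

Step 11
Reactants: 16 3,6-dihydro-1,2-dioxine (both C3 epimers)
Product: 17 (6S)-3-(3-chloropropyl)-3-methoxy-6-[2-(tert-butyldimethylsilyloxy)ethyl]-1,2-dioxane (both C3 epimers; the change of the C6 descriptor is formal, the geometry is unchanged)
Conditions: KO2CN=NCO2K (10 equiv), AcOH (20 equiv, slow addition), CH2Cl2/MeOH 4:1, 0 → 20 °C
Reagents that add atoms: none
Why: Diimide, formed by protonation and decarboxylation of the azodicarboxylate, transfers H2 to the ring C=C in a concerted syn fashion without attacking the O–O bond, the standard reduction of dihydro-1,2-dioxines; generating it with acid rather than an amine avoids Kornblum–DeLaMare fragmentation at the allylic C6–H.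

Step 12
Reactants: 17 1,2-dioxane silyl ether (both C3 epimers)
Product: 18 (3S,6S)-3-(3-chloropropyl)-6-(2-hydroxyethyl)-3-methoxy-1,2-dioxane
Conditions: camphorsulfonic acid (0.1 equiv), MeOH, 0 → 20 °C; NaHCO3; any minor C3 epimer resubmitted
Reagents that add atoms: methanol, CO
Why: Acid-catalysed ketal exchange through the cyclic peroxycarbenium ion (loss and recapture of methanol) should equilibrate C3 to the thermodynamic epimer with axial methoxy (anomeric effect) and both carbon substituents equatorial, which is the relative configuration of the target, while the same conditions cleave the primary silyl ether by methanolysis.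

Step 13
Reactants: 18 chloro alcohol
Product: 19 (3S,6S)-6-(2-hydroxyethyl)-3-(3-iodopropyl)-3-methoxy-1,2-dioxane
Conditions: NaI (8 equiv), acetone, reflux, dark
Reagents that add atoms: sodium iodide, [Na+].[I-]
Why: Finkelstein halide exchange (SN2) driven by precipitation of NaCl; neutral iodide in acetone should not reduce the dialkyl peroxide at this temperature.

Step 14
Reactants: 20 undec-1-yne
Product: 22 (E)-1-iodoundec-1-ene, via alkenylzirconocene chloride 21 (not isolated)
Conditions: Cp2Zr(H)Cl (1.2 equiv), THF, 20 °C; then I2 (1.2 equiv), 0 °C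
Reagents that add atoms: iodine, II
Why: Syn hydrozirconation of the terminal alkyne places zirconium on the terminal carbon, and iodinolysis of the C–Zr bond with retention gives the E vinyl iodide.

Step 15
Reactants: 22 (E)-1-iodoundec-1-ene
Product: 23 (E)-trimethyl(tridec-3-en-1-yn-1-yl)silane
Conditions: trimethylsilylacetylene (1.3 equiv), PdCl2(PPh3)2 (2 mol%), CuI (4 mol%), Et3N, THF, 20 °C
Reagents that add atoms: trimethylsilylacetylene, C#C[Si](C)(C)C
Why: Sonogashira coupling (oxidative addition of the vinyl iodide to zerovalent palladium, transmetalation from the copper acetylide, reductive elimination) with retention of the E geometry.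

Step 16
Reactants: 23 (E)-trimethyl(tridec-3-en-1-yn-1-yl)silane
Product: 24 (E)-tridec-3-en-1-yne
Conditions: K2CO3 (0.2 equiv), MeOH, 20 °C
Reagents that add atoms: none
Why: Base-catalysed methanolysis of the C(sp)–Si bond frees the terminal alkyne.

Step 17
Reactants: 19 iodo alcohol; 24 (E)-tridec-3-en-1-yne (1.3 equiv)
Product: 25 (3R,6S)-3-[(E)-hexadec-6-en-4-yn-1-yl]-6-(2-hydroxyethyl)-3-methoxy-1,2-dioxane
Conditions: [Pd(η3-C3H5)Cl]2 (2.5 mol%), 1,3-bis(1-adamantyl)imidazolium chloride (5 mol%), CuI (7.5 mol%), Cs2CO3 (1.4 equiv), DMF/Et2O 1:2, 45 °C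
Reagents that add atoms: none
Why: Sonogashira-type coupling of an unactivated primary alkyl iodide: the bulky N-heterocyclic carbene on zerovalent palladium promotes oxidative addition to the C(sp3)–I bond and suppresses β-hydride elimination, and transmetalation from the copper acetylide followed by reductive elimination forms the C(sp3)–C(sp) bond under a carbonate base mild enough for the peroxyketal and the free hydroxyl.

Step 18
Reactants: 25 enyne alcohol
Product: 27 [(3S,6R)-6-[(E)-hexadec-6-en-4-yn-1-yl]-6-methoxy-1,2-dioxan-3-yl]acetic acid (target; in the route numbering ketal carbon C3 is R and C6 is S), via β-peroxy aldehyde 26 (not isolated)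
Conditions: TEMPO (0.2 equiv), PhI(OAc)2 (2.5 equiv), MeCN/H2O 1:1, 20 °C
Reagents that add atoms: water, O
Why: Oxoammonium-mediated oxidation of the primary alcohol to the aldehyde and, through its hydrate, to the carboxylic acid in a weakly acidic medium in which the β-peroxy aldehyde should not eliminate and the peroxyketal and the enyne stay intact.

**Compound list**
1 | rac-ethyl 3-hydroxypent-4-enoate | CCOC(=O)CC(O)C=C | starting material
2 | ethyl (S)-3-acetoxypent-4-enoate | CCOC(=O)C[C@H](OC(C)=O)C=C | intermediate
3 | (S)-pent-4-ene-1,3-diol | OCC[C@H](O)C=C | intermediate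
4 | (S)-3-hydroxypent-4-en-1-yl 4-methylbenzenesulfonate | Cc1ccc(cc1)S(=O)(=O)OCC[C@H](O)C=C | intermediate (not isolated)
5 | (S)-2-vinyloxetane | C=C[C@@H]1CCO1 | intermediate
6 | (R)-3-hydroperoxypent-4-en-1-ol | OO[C@@H](C=C)CCO | intermediate
7 | (R)-tert-butyl({3-[(tert-butyldimethylsilyl)peroxy]pent-4-en-1-yl}oxy)dimethylsilane | CC(C)(C)[Si](C)(C)OO[C@@H](C=C)CCO[Si](C)(C)C(C)(C)C | intermediate (not isolated)
8 | (R)-tert-butyl[(3-hydroperoxypent-4-en-1-yl)oxy]dimethylsilane | OO[C@@H](C=C)CCO[Si](C)(C)C(C)(C)C | intermediate
9 | 4-chlorobutanoyl chloride | ClCCCC(Cl)=O | starting material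
10 | 1,6-dichlorohexan-3-one | ClCCCC(=O)CCCl | intermediate (not isolated)
11 | 6-chlorohex-1-en-3-one | C=CC(=O)CCCCl | intermediate
12 | 1-bromo-6-chlorohexan-3-one | BrCCC(=O)CCCCl | intermediate (not isolated)
13 | 1-bromo-6-chloro-3,3-dimethoxyhexane | BrCCC(OC)(OC)CCCCl | intermediate
14 | 6-chloro-3,3-dimethoxyhex-1-ene | C=CC(OC)(OC)CCCCl | intermediate
15 | tert-butyl{[(3R)-3-[(6-chloro-3-methoxyhex-1-en-3-yl)peroxy]pent-4-en-1-yl]oxy}dimethylsilane, both epimers at the ketal carbon | C=CC(OC)(CCCCl)OO[C@@H](C=C)CCO[Si](C)(C)C(C)(C)C | intermediate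
16 | (6R)-3-(3-chloropropyl)-3-methoxy-6-[2-(tert-butyldimethylsilyloxy)ethyl]-3,6-dihydro-1,2-dioxine, both C3 epimers | ClCCCC1(OC)C=C[C@@H](CCO[Si](C)(C)C(C)(C)C)OO1 | intermediate
17 | (6S)-3-(3-chloropropyl)-3-methoxy-6-[2-(tert-butyldimethylsilyloxy)ethyl]-1,2-dioxane, both C3 epimers | ClCCCC1(OC)CC[C@@H](CCO[Si](C)(C)C(C)(C)C)OO1 | intermediate
18 | (3S,6S)-3-(3-chloropropyl)-6-(2-hydroxyethyl)-3-methoxy-1,2-dioxane | ClCCC[C@]1(OC)CC[C@@H](CCO)OO1 | intermediate
19 | (3S,6S)-6-(2-hydroxyethyl)-3-(3-iodopropyl)-3-methoxy-1,2-dioxane | ICCC[C@]1(OC)CC[C@@H](CCO)OO1 | intermediate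
20 | undec-1-yne | CCCCCCCCCC#C | starting material
21 | (E)-undec-1-en-1-ylzirconocene chloride | CCCCCCCCC/C=C/[Zr+2]Cl.c1cc[cH-]c1.c1cc[cH-]c1 | intermediate (not isolated)
22 | (E)-1-iodoundec-1-ene | CCCCCCCCC/C=C/I | intermediate
23 | (E)-trimethyl(tridec-3-en-1-yn-1-yl)silane | CCCCCCCCC/C=C/C#C[Si](C)(C)C | intermediate
24 | (E)-tridec-3-en-1-yne | CCCCCCCCC/C=C/C#C | intermediate
25 | (3R,6S)-3-[(E)-hexadec-6-en-4-yn-1-yl]-6-(2-hydroxyethyl)-3-methoxy-1,2-dioxane | CCCCCCCCC/C=C/C#CCCC[C@]1(OC)CC[C@@H](CCO)OO1 | intermediate
26 | [(3S,6R)-6-[(E)-hexadec-6-en-4-yn-1-yl]-6-methoxy-1,2-dioxan-3-yl]acetaldehyde | CCCCCCCCC/C=C/C#CCCC[C@]1(OC)CC[C@@H](CC=O)OO1 | intermediate (not isolated)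
27 | [(3S,6R)-6-[(E)-hexadec-6-en-4-yn-1-yl]-6-methoxy-1,2-dioxan-3-yl]acetic acid | CCCCCCCCC/C=C/C#CCCC[C@]1(OC)CC[C@@H](CC(=O)O)OO1 | target

**Count**
Total steps: 18. Longest linear sequence: 12 steps (1–5, 9–13, 17, 18).

**Steps most likely to fail**

Step 4. The Lewis-acid-bound vinyloxetane may ionise to an allyl cation instead of undergoing direct displacement. That would erode the enantiomeric purity of the future C6 and send part of the nucleophile to the terminal alkene carbon with allylic transposition. The fallback leaves the oxetane aside and sets out from diol 3. Selective silylation of the primary hydroxyl (TBSCl, imidazole, CH2Cl2, −20 °C) should give (S)-5-[(tert-butyldimethylsilyl)oxy]pent-1-en-3-ol F1. Mesylation (MsCl, Et3N, CH2Cl2, −30 °C) gives (S)-5-[(tert-butyldimethylsilyl)oxy]pent-1-en-3-yl methanesulfonate F2. F2 is displaced at once with the caesium salt of 2-methoxyprop-2-yl hydroperoxide (CsOH, DMF, 0 °C), a known SN2 route from secondary sulfonates to protected hydroperoxides with inversion, giving (R)-tert-butyl({3-[(2-methoxypropan-2-yl)peroxy]pent-4-en-1-yl}oxy)dimethylsilane F3. Brief treatment with aqueous acetic acid in THF at 0 °C should release the hydroperoxide and rejoin the route at 8, so steps 3–5 are bypassed.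

Step 10. The ruthenium species may cleave or rearrange the O–O bond of the allylic peroxide or of the dihydrodioxine formed, and closure onto the vinyl group at the fully substituted ketal carbon may be slow enough for oligomerisation to take over. The fallback moves the metathesis to an intermolecular, unhindered pair and closes the ring through the C3–O2 bond instead. It sets out from 7 (isolated by leaving out the methanolysis of step 5) and enone 11. Cross-metathesis with the same catalyst (CH2Cl2, 40 °C) should give (R,E)-9-[(tert-butyldimethylsilyl)oxy]-7-[(tert-butyldimethylsilyl)peroxy]-1-chloronon-5-en-4-one F4. Diimide reduction (KO2CN=NCO2K, AcOH) gives (S)-9-[(tert-butyldimethylsilyl)oxy]-7-[(tert-butyldimethylsilyl)peroxy]-1-chlorononan-4-one F5. Camphorsulfonic acid in methanol then removes both silyl groups; the δ-hydroperoxy ketone closes to the cyclic peroxyhemiketal, and methanol exchange under thermodynamic control rejoins the route at 18. This fallback also makes steps 6–9 and 11–12 in their present form unnecessary.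

Step 17. The electron-rich zerovalent palladium or the copper acetylide may cleave the O–O bond reductively, and β-hydride elimination from the alkylpalladium intermediate may compete with coupling. The fallback separates the two bond formations and sets out from 19 and 22. SN2 alkylation of the lithium acetylide–ethylenediamine complex (3 equiv, DMSO, 15 °C) with iodide 19 should give (3R,6S)-6-(2-hydroxyethyl)-3-methoxy-3-(pent-4-yn-1-yl)-1,2-dioxane F6. An sp–sp2 Sonogashira coupling of F6 with vinyl iodide 22 (Pd(PPh3)4, CuI, Et3N, THF, 20 °C), a coupling type established for alkynes on 3-methoxy-1,2-dioxanes, rejoins the route at 25; steps 15 and 16 are then not needed.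

**Further compounds**
F1 | step 4 | (S)-5-[(tert-butyldimethylsilyl)oxy]pent-1-en-3-ol | C=C[C@@H](O)CCO[Si](C)(C)C(C)(C)C
F2 | step 4 | (S)-5-[(tert-butyldimethylsilyl)oxy]pent-1-en-3-yl methanesulfonate | C=C[C@@H](OS(C)(=O)=O)CCO[Si](C)(C)C(C)(C)C
F3 | step 4 | (R)-tert-butyl({3-[(2-methoxypropan-2-yl)peroxy]pent-4-en-1-yl}oxy)dimethylsilane | C=C[C@H](OOC(C)(C)OC)CCO[Si](C)(C)C(C)(C)C
F4 | step 10 | (R,E)-9-[(tert-butyldimethylsilyl)oxy]-7-[(tert-butyldimethylsilyl)peroxy]-1-chloronon-5-en-4-one | CC(C)(C)[Si](C)(C)OO[C@@H](/C=C/C(=O)CCCCl)CCO[Si](C)(C)C(C)(C)C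
F5 | step 10 | (S)-9-[(tert-butyldimethylsilyl)oxy]-7-[(tert-butyldimethylsilyl)peroxy]-1-chlorononan-4-one | CC(C)(C)[Si](C)(C)OO[C@@H](CCC(=O)CCCCl)CCO[Si](C)(C)C(C)(C)C
F6 | step 17 | (3R,6S)-6-(2-hydroxyethyl)-3-methoxy-3-(pent-4-yn-1-yl)-1,2-dioxane | C#CCCC[C@]1(OC)CC[C@@H](CCO)OO1
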